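(The numbers in the tables come from a simulation on assumed constants; noise was put on by code.)

In a one-step world with electrophile and nucleophile charged in equal amounts, the fraction of electrophile left is a = τ/(τ + t). Here τ is the second-order half-life, and at fixed equivalents it stretches as the charge shrinks.

| flask | electrophile | nucleophile | free base | scavenger | remark | time |
|---|---|---|---|---|---|---|
| noon | 20 mM | 0.90 equiv | 1.5 equiv | 1.5 equiv | run made earlier |  |
| dawn | 20 mM | 0.90 equiv | 2.4 equiv | 1.5 equiv | run made earlier |  |
| autumn | 20 mM | 1.8 equiv | 1.1 equiv | 1.5 equiv | run made earlier |  |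
| flask | 20 mM | 0.900 equiv | 1.10 equiv | 1.50 equiv |  | 5.0 d |

| run | time / d | electrophile / % | target / % |
|---|---|---|---|
| noon | 0.417 | 73.6 | 25.1 |
| noon | 0.833 | 61.3 | 33.1 |
| noon | 1.25 | 53.2 | 35.7 |
| noon | 1.67 | 46.4 | 39.1 |
| noon | 2.00 | 41.2 | 39.9 |
| noon | 2.50 | 36.3 | 41.9 |
| noon | 3.00 | 31.6 | 42.5 |
| dawn | 0.250 | 81.3 | 18.0 |
| dawn | 0.333 | 76.3 | 19.7 |
| dawn | 0.500 | 71.3 | 27.7 |
| dawn | 0.833 | 60.8 | 32.1 |
| dawn | 1.25 | 52.8 | 35.6 |
| dawn | 2.08 | 40.9 | 41.7 |
| dawn | 3.00 | 30.7 | 44.7 |
| autumn | 0.250 | 65.7 | 32.2 |
| autumn | 0.417 | 53.1 | 43.1 |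
| autumn | 0.833 | 35.7 | 56.1 |
| autumn | 1.67 | 18.5 | 66.1 |
| autumn | 3.00 | 8.1 | 71.3 |

(scatter of a reading: 0.5 percentage points)

- the numbers in the tables scatter by 0.5 percentage points (one standard deviation)
- the earlier runs do not show how much of nucleophile is bound; that part of a forecast is a guess

1. part of the electrophile that has reacted at 5.0 d
2. share of free nucleophile in free nucleophile and protonated nucleophile together, at 5.0 d

Which numbers must be known well? Free base matters little over the range from noon to dawn: it rises from 1.5 equiv to 2.4 equiv, and the electrophile left at 3.00 d moves by 0.9 percentage points, with a scatter of 0.5 points. Autumn, with 1.8 equiv of nucleophile and 1.1 equiv of free base, leaves 8.1% at that time, and noon, with 0.90 equiv and 1.5 equiv, leaves 31.6%. Two settings differ there, and the gap of 23 points is far wider than the one from noon to dawn. Scavenger is the same in all three runs, so they cannot show its weight. The flask shares noon's nucleophile, 0.900 equiv, but has 1.10 equiv of free base, a level no earlier run shows beside so little nucleophile; it takes τ from noon all the same. With noon treated as that one-step world, its last reading gives an apparent half-life at the charge of 1.39 d. For the flask at 5.0 d, this reckoning gives 78.3% reacted.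

The forecast says 80% (74% to 85%), above this reckoning. For the free share it says 40% (15% to 70%): “The free share is a guess”.

The flask gives 82.2% reacted and a free share of 57.8%.

    electrophile + nucleophile → acid set free + target (k = 2.40 M⁻¹ h⁻¹)
    nucleophile + acid set free ⇌ protonated nucleophile, settled at all times (K = 7800 M⁻¹)
    acid set free + free base ⇌ salt of the base (K = 2.30 × 10⁶ M⁻¹, k = 11.0 M⁻¹ h⁻¹)
    electrophile + target → side product (k = 0.540 M⁻¹ h⁻¹)
    nucleophile + acid set free ⇌ idle adduct, settled at all times (K = 110 M⁻¹)
    acid set free + scavenger → scavenged by-product (k = 15.0 M⁻¹ h⁻¹)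

The flask stands 3.9 points above the half-life reckoning, and its free share stands 18 points above the forecast. A neighbour is charged with 5.0 mM of electrophile, a quarter of the flask's charge, with the same equivalents and time. For this neighbour τ stretches to 5.54 d, and the reckoning gives 47.4% reacted. The neighbour reaches 50.3%, with 39.3% of its charge as target and, each side product counted as two, 11.0% as side product.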